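## Structural features

The target is a labdane, methyl (13S)-6β-acetoxy-8α-hydroxylabdan-15-oate: a trans-fused decalin (ring A = C1–C5/C10, ring B = C5–C10) with a six-carbon chain (C11–C16) on C9 that ends in a methyl ester and carries a methyl-bearing stereocentre at C13. Five of the six stereocentres (C5, C6, C8, C9, C10) are contiguous around ring B and are flanked by three fully substituted carbons (C4, C8, C10). C13 is separated from the ring by two methylenes, so it cannot be controlled from the bicycle. The β face is crowded: the C19 and C20 methyls, the 6β-acetate and the C17 methyl are all axial and 1,3-related. Fragile points are the tertiary 8α-hydroxyl (dehydration), the axial secondary acetate (hydrolysis, elimination) and the methyl ester, which must be distinguished from any other ester used on the way. The real difficulty is to set C6, C8 and C9 on a ring whose neighbours are quaternary, with no stereochemical relay to C13. The feature exploited is that C8 carries a one-carbon branch (C17) plus oxygen and C9 carries a chain whose first bond (C11–C12) can be an alkene. The C8–C9 bond of ring B is therefore the bond that an ene-type union of a C8≡C17 alkyne with a C9=C11 alkene would make, leaving an 8(17)-methylene for hydration and an 11-ene for hydrogenation.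

## Logic of the disconnections

25 is taken back to 24 without cutting a skeletal bond: the saturated C11–C12 unit is the hydrogenation product of the E-alkene left by the ring-forming step. Nothing extra is introduced. The forward demand is that hydrogenation must not move the double bond toward C13, and must spare the tertiary alcohol and both esters.

24 is taken back to 22 by cutting C8–O: the tertiary carbinol with its methyl is the Markovnikov hydrate of a 1,1-disubstituted alkene. This removes one stereocentre and postpones the most fragile group to the penultimate step. The forward step must prefer the exocyclic alkene over the 11-ene and deliver oxygen to the α face.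

22 is taken back to 21 by cutting C8–C9 (the key cut). Ring B opens, the C9 stereocentre disappears and a monocyclic ring A with two arms remains. 21 and 22 were rebuilt atom by atom from 25 and agree with it at C5, C6, C10 and C13 (C13 is S in 21 and 25 but R in 22–24 only because the 11-ene changes the priorities). The forward step must close 6-exo, place C11 equatorial on C9 and eliminate toward C12. 21 keeps the acetate of 25 (inert, homopropargylic), a free terminal alkyne and the Z alkene that a Wittig reaction delivers.

21 is taken back to 15 and 19 (through 20) by cutting C9=C11. This is the convergent junction, and placing it last means that the chain methyl ester never meets a hydride reagent. The forward step must take a hindered aldehyde with no α-hydrogen faster than the acetate or the ylide's own ester, and give the Z alkene.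

19 is taken back through 18 and 17 to 16 by cutting C11–P and C11–I back to the carboxyl carbon. C13 is bought with the chiral pool. The only demand is reduction of the acid beside the ester.

15 is taken back through 14 and 13 to 11 by cutting C6–C7 and the acetyl C–O bond. The C9 aldehyde is carried as a dioxolane, so that the C6 formyl group is the only carbonyl present when the C6 centre is made. The forward step must select one face of a formyl group flanked by two quaternary carbons by reagent control.

11 is taken back through 10, 9 and 7 to 5 by cutting both C4–CH3 bonds and restoring the C3 oxygen and the C1=C2 alkene. The enone makes C4 the only enolisable ketone position (C10 is quaternary) and is then erased. The deoxygenation must tolerate the acetal, which rules out thioacetal chemistry and favours reductive triflation and hydrogenolysis.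

5 is taken back through 4 to 1 and 2 by cutting C1–C10 and C4–C5 ([4+2]). Ring A appears with C5 and C10 set, and with the two carbonyl arms (C6 ester, C9 aldehyde) already different. The forward step needs aldehyde-controlled regiochemistry, catalyst-controlled face selectivity, and acetalisation of the aldehyde in preference to the enone.

## Other disconnections considered

Alternative 1: Cuts C5–C10 and C8–C9 together. An open-chain siloxytrienal A2, (2E,8Z,10E)-9-(tert-butyldimethylsilyloxy)-3,7,7-trimethyldodeca-2,8,10-trienal, would undergo a type 1 intramolecular Diels–Alder reaction under a chiral oxazaborolidinium triflimide to give the trans-fused aldehyde A1 with a C6=C7 silyl enol ether.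
- In favour: two rings, two C–C bonds and the C5, C9 and C10 centres arise in one catalytic asymmetric step, the gem-dimethyl group is carried in the chain, and the C6 oxygen is present from the start. On ring construction and early C6 oxygenation this plan is better than the chosen one.
- Against: the dienophile is a β,β-disubstituted enal and the diene terminus C5 is neopentyl, so C5–C10 must form between two very hindered carbons. The acid-labile siloxydiene must also survive a strong cationic Lewis acid, where stepwise Michael-type paths and protodesilylation are plausible leaks.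
- Against: C8 emerges as a methyl-bearing CH, so the 8α-hydroxyl still needs an oxidation sequence across C7/C8, and the chain with C13 must be attached at C11 afterwards.
- Comparison: a concerted cycloaddition with a well-understood catalyst model is mechanistically at least the equal of a palladium hydride cycle. The steric demand at its forming bond is higher than at C8–C9 of 21. A2 needs three defined alkene geometries and A1 needs roughly eight further operations, so no saving in steps is foreseen.

Alternative 2: Cuts C4–C5 in ring A. A symmetric resorcinol-derived bis(enol ether) A4, carrying an (R)-epoxy side chain on the future C10, would be treated with BF3·OEt2. The epoxide opens at C4, one of the two diastereotopic enol ether carbons attacks, and acidic work-up would unveil the hydroxy-dione A3 after equilibration at C5.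
- In favour: the decalin with the C4 gem-dimethyl group, the C10 quaternary centre and oxygen at both C6 and C8 is reached in very few steps from an aromatic compound. On brevity to the bicyclic core this plan is the better one, and on using a single early source of asymmetry the two are equal.
- Against: the C3 hydroxyl must be removed, the two carbonyls of a 1,3-dione must be told apart, and the chain must be attached at C9 by dianion alkylation.
- Against: a methyl nucleophile would be expected to add to C8 from the open α face, giving the wrong 8β-hydroxy arrangement, so a methylenation and hydration endgame like the present one would still be needed.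
- Against: the relay from the epoxide centre to C10 depends on which chair-like fold (C20 axial or equatorial) is preferred for attack on a planar dienol ether. This is less secure than a catalyst-controlled cycloaddition.
- Comparison: structurally more direct to the ring system. Mechanistically it is a simple cationic closure but sensitive to epoxide rearrangement and O-attack. In step economy it is probably equal once deoxygenation, carbonyl differentiation and chain attachment are counted.

Alternative 3: Cuts C6–C7. An aldehyde A6 (C6 formyl on C5, isopropenyl C8(=C7)C17 and the chain on C9) would be treated with FeCl2 and tert-butyl hydroperoxide. The acyl radical adds 6-endo to C7 and the tertiary C8 radical is capped as the tert-butyl peroxide A5.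
- In favour: ring B, the C6 carbonyl and the C8 oxygen arrive in one operation, and only O–O cleavage, ketone reduction from the α face and acetylation remain. In delivering both ring-B oxygens during ring closure and in the brevity of the endgame it is the equal of, or better than, the chosen plan. A radical also tolerates crowding at the forming bond better than a carbopalladation.
- Against: C9 must already be a stereocentre in an open chain beside quaternary C10, where no ring controls it. The hardest stereochemical problem is thus moved to the least controllable stage.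
- Against: hydrogen abstraction could also occur at the allylic C9–H and C17 positions, the α-branched acyl radical may lose CO before the slow 6-endo closure, and A5 could lose tert-butyl hydroperoxide across C7–C8.
- Comparison: the chosen path sets C9 in the ring-forming step through a chair, which this alternative cannot. Step counts would be similar only if A6 could be made with C9 controlled in about ten steps.

Key step: step 14

Assumption: (S)-3-methylglutaric acid monomethyl ester (16) is taken as purchasable in high enantiomeric purity, as the product of enzymatic desymmetrisation of the prochiral diester or anhydride.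
Assumption: labdane numbering (C1–C20) is used for positions in every intermediate.

## Route

Step 1
Reactants: 1 ethyl (2E)-3-methyl-4-oxobut-2-enoate; 2 (1E)-3-[(tert-butyldimethylsilyl)oxy]-N,N-dimethylbuta-1,3-dien-1-amine
Product: 4 ethyl (1S,2S)-2-formyl-2-methyl-5-oxocyclohex-3-ene-1-carboxylate, via Diels–Alder cycloadduct 3 (not isolated)
Conditions: 1-naphthyl-TADDOL (20 mol %, the enantiomer that delivers the drawn configuration), PhMe, −78 °C; then 1 M HCl, THF, 0 °C
Reagents that add atoms: none
Why: Normal-demand Diels–Alder reaction under hydrogen-bond catalysis by the chiral diol: the formyl group is the stronger acceptor, so the CH2 terminus of 2 should bond to the ester-bearing carbon (C5) and the amino-bearing terminus to the methyl-bearing carbon (C10), and the E geometry of 1 is carried over as the trans CHO/CO2Et relation. The choice of diol antipode fixes C5 and C10 (the diol is proposed by analogy with α-substituted acroleins, and both antipodes are equally available); acid then cleaves the silyl enol ether and eliminates dimethylamine to give the enone.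

Step 2
Reactants: 4 ethyl (1S,2S)-2-formyl-2-methyl-5-oxocyclohex-3-ene-1-carboxylate
Product: 5 ethyl (1S,2S)-2-(1,3-dioxolan-2-yl)-2-methyl-5-oxocyclohex-3-ene-1-carboxylate
Conditions: HOCH2CH2OH, PPTS (cat.), PhH, reflux (Dean–Stark)
Reagents that add atoms: ethylene glycol, OCCO
Why: Acetalisation should be selective for the aldehyde because the conjugated ketone is a much weaker electrophile; the dioxolane masks C9 through all carbanion and hydride steps.

Step 3
Reactants: 5 ethyl (1S,2S)-2-(1,3-dioxolan-2-yl)-2-methyl-5-oxocyclohex-3-ene-1-carboxylate
Product: 7 ethyl (1R,2S)-2-(1,3-dioxolan-2-yl)-2,6,6-trimethyl-5-oxocyclohex-3-ene-1-carboxylate, via monomethyl enone 6 (not isolated)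
Conditions: LiN(iPr)2, THF, −78 °C; MeI; then LiN(iPr)2, −78 °C; MeI, DMPU, −78 → 0 °C
Reagents that add atoms: iodomethane, CI
Why: Kinetic enolate alkylation: C10 is quaternary, so the ketone can enolise only toward C4, and this position is deprotonated far faster than the hindered ester α-hydrogen at C5, which keeps its configuration. The second deprotonation and methylation in the same flask completes the C4 gem-dimethyl group.

Step 4
Reactants: 7 ethyl (1R,2S)-2-(1,3-dioxolan-2-yl)-2,6,6-trimethyl-5-oxocyclohex-3-ene-1-carboxylate
Product: 9 ethyl (1S,6S)-6-(1,3-dioxolan-2-yl)-2,2,6-trimethyl-3-[(trifluoromethanesulfonyl)oxy]cyclohex-3-ene-1-carboxylate, via lithium enolate 8 (not isolated)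
Conditions: Li[HB(sBu)3], THF, −78 °C; then PhNTf2, −78 °C → rt
Reagents that add atoms: N-phenylbis(trifluoromethanesulfonimide), O=S(=O)(N(c1ccccc1)S(=O)(=O)C(F)(F)F)C(F)(F)F
Why: Conjugate reduction of the enone by the bulky trialkylborohydride (1,2-attack is blocked by the C4 gem-dimethyl group) gives the C2=C3 enolate regiospecifically, which is O-triflated in the same flask; the hindered ester should be untouched at −78 °C.

Step 5
Reactants: 9 ethyl (1S,6S)-6-(1,3-dioxolan-2-yl)-2,2,6-trimethyl-3-[(trifluoromethanesulfonyl)oxy]cyclohex-3-ene-1-carboxylate
Product: 10 ethyl (1S,2S)-2-(1,3-dioxolan-2-yl)-2,6,6-trimethylcyclohexane-1-carboxylate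
Conditions: H2 (3 atm), PtO2, NaHCO3, EtOAc, rt
Reagents that add atoms: none
Why: Hydrogenolysis and hydrogenation of an enol triflate over platinum removes the C3 oxygen and saturates ring A in one operation; bicarbonate takes up the triflic acid so that the acetal survives, and no dithioacetal chemistry (which would exchange with the dioxolane) is needed.

Step 6
Reactants: 10 ethyl (1S,2S)-2-(1,3-dioxolan-2-yl)-2,6,6-trimethylcyclohexane-1-carboxylate
Product: 11 (1S,2S)-2-(1,3-dioxolan-2-yl)-2,6,6-trimethylcyclohexane-1-carbaldehyde
Conditions: iBu2AlH, CH2Cl2, −78 °C; aq. potassium sodium tartrate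
Reagents that add atoms: none
Why: Partial reduction of an ester: the tetrahedral aluminium hemiacetal of this very hindered ester should persist at −78 °C and collapse to the aldehyde only on work-up; no other ester is in the molecule at this stage.

Step 7
Reactants: 11 (1S,2S)-2-(1,3-dioxolan-2-yl)-2,6,6-trimethylcyclohexane-1-carbaldehyde
Product: 13 (1R)-1-[(1S,2S)-2-(1,3-dioxolan-2-yl)-2,6,6-trimethylcyclohexyl]but-3-yn-1-ol, via borinate 12 (not isolated)
Conditions: (+)-Ipc2BOMe, CH2=C=CHMgBr, Et2O, 0 °C; then 11, −78 °C → rt; NaOH, H2O2
Reagents that add atoms: allenyl(diisopinocampheyl)borane from (−)-α-pinene (formed from (+)-Ipc2BOMe and allenylmagnesium bromide, C=C=C[Mg]Br), C=C=CB([C@H]1C[C@H]2C[C@@H]([C@@H]1C)C2(C)C)[C@H]1C[C@H]2C[C@@H]([C@@H]1C)C2(C)C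
Why: Asymmetric propargylboration (SE2′ transfer from the allenylborane through a six-membered transition state) creates C6–C7 and the C6 carbinol. With a formyl group flanked by two similar quaternary carbons the substrate bias should be small, so the isopinocampheyl groups from (−)-α-pinene are expected to direct attack to the Re face and give the 6R (6β-oxygen) configuration.

Step 8
Reactants: 13 (1R)-1-[(1S,2S)-2-(1,3-dioxolan-2-yl)-2,6,6-trimethylcyclohexyl]but-3-yn-1-ol
Product: 14 (1R)-1-[(1S,2S)-2-(1,3-dioxolan-2-yl)-2,6,6-trimethylcyclohexyl]but-3-yn-1-yl acetate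
Conditions: Ac2O, DMAP, pyridine, CH2Cl2, 40 °C
Reagents that add atoms: acetic anhydride, CC(=O)OC(C)=O
Why: DMAP-catalysed acylation of the hindered secondary alcohol installs the acetate of the target, which then serves as the only hydroxyl protection needed.

Step 9
Reactants: 14 (1R)-1-[(1S,2S)-2-(1,3-dioxolan-2-yl)-2,6,6-trimethylcyclohexyl]but-3-yn-1-yl acetate
Product: 15 (1R)-1-[(1S,2S)-2-formyl-2,6,6-trimethylcyclohexyl]but-3-yn-1-yl acetate
Conditions: 2 M HCl, THF, 40 °C
Reagents that add atoms: water, O
Why: Acid hydrolysis of the dioxolane releases the C9 aldehyde, which has no α-hydrogen and cannot epimerise, and cannot form a lactol now that O6 is acylated; the acetate and the terminal alkyne should be stable to dilute acid.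

Step 10
Reactants: 16 (3S)-5-methoxy-3-methyl-5-oxopentanoic acid
Product: 17 methyl (3S)-5-hydroxy-3-methylpentanoate
Conditions: BH3·SMe2, THF, 0 °C → rt
Reagents that add atoms: none
Why: Borane reduces a carboxylic acid much faster than an ester, so only the acid terminus (the future C11) becomes the primary alcohol; the stereocentre is untouched.

Step 11
Reactants: 17 methyl (3S)-5-hydroxy-3-methylpentanoate
Product: 18 methyl (3R)-5-iodo-3-methylpentanoate
Conditions: I2, PPh3, imidazole, CH2Cl2, 0 °C
Reagents that add atoms: iodine, II
Why: Appel-type iodination of the primary alcohol under neutral conditions; prompt conversion avoids lactonisation of the hydroxy ester (the descriptor changes to R by priority only).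

Step 12
Reactants: 18 methyl (3R)-5-iodo-3-methylpentanoate
Product: 19 [(3R)-5-methoxy-3-methyl-5-oxopentyl]triphenylphosphonium iodide
Conditions: PPh3, MeCN, reflux
Reagents that add atoms: triphenylphosphine, c1ccc(cc1)P(c1ccccc1)c1ccccc1
Why: SN2 quaternisation of triphenylphosphine by the primary iodide gives the Wittig salt.

Step 13
Reactants: 15 (1R)-1-[(1S,2S)-2-formyl-2,6,6-trimethylcyclohexyl]but-3-yn-1-yl acetate; 19 [(3R)-5-methoxy-3-methyl-5-oxopentyl]triphenylphosphonium iodide
Product: 21 methyl (3S,5Z)-6-[(1R,2S)-2-[(1R)-1-acetoxybut-3-yn-1-yl]-1,3,3-trimethylcyclohexyl]-3-methylhex-5-enoate, via phosphorus ylide 20 (not isolated)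
Conditions: NaN(SiMe3)2 (slight deficit), THF, −78 → 0 °C; then 15, −78 → 0 °C
Reagents that add atoms: none
Why: Wittig olefination with a non-stabilised ylide under salt-free conditions should give the Z alkene, particularly with an α-quaternary aldehyde. The ylide is made with a slight deficit of base at low temperature so that its own ester, the acetate and the alkyne C–H of 15 are not attacked, and the chain ester enters only here, after the last hydride step.

Step 14
Reactants: 21 methyl (3S,5Z)-6-[(1R,2S)-2-[(1R)-1-acetoxybut-3-yn-1-yl]-1,3,3-trimethylcyclohexyl]-3-methylhex-5-enoate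
Product: 22 methyl (13R)-6β-acetoxylabda-8(17),11E-dien-15-oate (5S,6R,9S,10R)
Conditions: Pd2(dba)3·CHCl3 (5 mol %), P(o-Tol)3 (20 mol %), AcOH (1 equiv), PhMe, 60 °C
Reagents that add atoms: none
Why: Acetic acid converts zerovalent palladium into H–Pd–OAc, which adds across the terminal alkyne with palladium on C8 and hydrogen on C17; the C8 vinylpalladium inserts the C9=C11 alkene by syn carbopalladation, and β-hydride elimination from C12 releases the 1,4-diene and returns zerovalent palladium. The closest known reaction type is the palladium-catalysed cycloisomerisation (Alder-ene) of 1,6- and 1,7-enynes to 1,4-dienes with an exocyclic methylene. Ring B closes 6-exo-trig through a chair-like array C8–C7–C6–C5–C10–C9 that ring A already holds in place, with the C6 acetate axial and no axial group yet on sp2 C8. The new stereocentre C9 is controlled by the existing C5 and C10 centres: in the chair the inserting alkene lies either anti to C5 (C11 equatorial, β) or under ring A (C11 axial, α). The Z geometry puts C12 beside the small C20 methyl in the first case but against C5 and the α face of ring A in the second, so C11 should end β and H9 α. Hydropalladation regiochemistry is secured by the terminal alkyne and by the tether, since only a C8–Pd species can reach C9. Elimination toward C12 and not toward C9–H is expected because the new 8(17)-alkene can stay bound to palladium and hold C9–H out of syn-coplanarity, while the C12 hydrogens rotate freely. The homopropargylic acetate cannot ionise to an allyl complex and the ester is inert, so no protecting-group change is needed.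

Step 15
Reactants: 22 methyl (13R)-6β-acetoxylabda-8(17),11E-dien-15-oate
Product: 24 methyl (13R)-6β-acetoxy-8α-hydroxylabd-11E-en-15-oate (5S,6R,8R,9R,10S), via 8α-hydroperoxide 23 (not isolated)
Conditions: Mn(dpm)3 (20 mol %), PhSiH3, O2 (1 atm), iPrOH/CH2Cl2, 0 °C; then PPh3
Reagents that add atoms: dioxygen, O=O
Why: Mukaiyama hydration by hydrogen-atom transfer: the manganese hydride delivers H to C17 of the 1,1-disubstituted alkene (the 1,2-disubstituted 11-ene is much slower). The tertiary C8 radical should capture O2 from the α (equatorial) face because the β face is screened by the axial C20 methyl and the 6β-acetate; the phosphine completes reduction of the hydroperoxide.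

Step 16
Reactants: 24 methyl (13R)-6β-acetoxy-8α-hydroxylabd-11E-en-15-oate
Product: 25 methyl (13S)-6β-acetoxy-8α-hydroxylabdan-15-oate (5S,6R,8R,9R,10S)
Conditions: H2 (1 atm), PtO2, EtOAc, rt
Reagents that add atoms: none
Why: Heterogeneous hydrogenation of the disubstituted alkene; platinum is chosen over palladium to suppress double-bond migration toward C13, so the chain stereocentre is preserved (its descriptor returns to S by priority).

## Compound list

1 | ethyl (2E)-3-methyl-4-oxobut-2-enoate | CCOC(=O)/C=C(\C)C=O | starting material
2 | (1E)-3-[(tert-butyldimethylsilyl)oxy]-N,N-dimethylbuta-1,3-dien-1-amine | CN(C)/C=C/C(=C)O[Si](C)(C)C(C)(C)C | starting material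
3 | ethyl (1S,5S,6R)-5-(dimethylamino)-6-formyl-6-methyl-3-[(tert-butyldimethylsilyl)oxy]cyclohex-3-ene-1-carboxylate (endo adduct, amino cis to formyl) | CCOC(=O)[C@H]1CC(O[Si](C)(C)C(C)(C)C)=C[C@H](N(C)C)[C@]1(C)C=O | intermediate (not isolated)
4 | ethyl (1S,2S)-2-formyl-2-methyl-5-oxocyclohex-3-ene-1-carboxylate | CCOC(=O)[C@H]1CC(=O)C=C[C@]1(C)C=O | intermediate
5 | ethyl (1S,2S)-2-(1,3-dioxolan-2-yl)-2-methyl-5-oxocyclohex-3-ene-1-carboxylate | CCOC(=O)[C@H]1CC(=O)C=C[C@]1(C)C1OCCO1 | intermediate
6 | ethyl (1S,2S,6RS)-2-(1,3-dioxolan-2-yl)-2,6-dimethyl-5-oxocyclohex-3-ene-1-carboxylate (epimers at the new methyl centre, erased in the second alkylation) | CCOC(=O)[C@H]1C(C)C(=O)C=C[C@]1(C)C1OCCO1 | intermediate (not isolated)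
7 | ethyl (1R,2S)-2-(1,3-dioxolan-2-yl)-2,6,6-trimethyl-5-oxocyclohex-3-ene-1-carboxylate | CCOC(=O)[C@H]1C(C)(C)C(=O)C=C[C@]1(C)C1OCCO1 | intermediate
8 | lithium (4S,5S)-4-(1,3-dioxolan-2-yl)-5-(ethoxycarbonyl)-4,6,6-trimethylcyclohex-1-en-1-olate | CCOC(=O)[C@H]1C(C)(C)C([O-])=CC[C@]1(C)C1OCCO1.[Li+] | intermediate (not isolated)
9 | ethyl (1S,6S)-6-(1,3-dioxolan-2-yl)-2,2,6-trimethyl-3-[(trifluoromethanesulfonyl)oxy]cyclohex-3-ene-1-carboxylate | CCOC(=O)[C@H]1C(C)(C)C(OS(=O)(=O)C(F)(F)F)=CC[C@]1(C)C1OCCO1 | intermediate
10 | ethyl (1S,2S)-2-(1,3-dioxolan-2-yl)-2,6,6-trimethylcyclohexane-1-carboxylate | CCOC(=O)[C@H]1C(C)(C)CCC[C@]1(C)C1OCCO1 | intermediate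
11 | (1S,2S)-2-(1,3-dioxolan-2-yl)-2,6,6-trimethylcyclohexane-1-carbaldehyde | O=C[C@H]1C(C)(C)CCC[C@]1(C)C1OCCO1 | intermediate
12 | (1R)-1-[(1S,2S)-2-(1,3-dioxolan-2-yl)-2,6,6-trimethylcyclohexyl]but-3-yn-1-yl bis(isopinocampheyl)borinate (isopinocampheyl groups from (−)-α-pinene) | C#CC[C@@H](OB([C@H]1C[C@H]2C[C@@H]([C@@H]1C)C2(C)C)[C@H]1C[C@H]2C[C@@H]([C@@H]1C)C2(C)C)[C@H]1C(C)(C)CCC[C@]1(C)C1OCCO1 | intermediate (not isolated)
13 | (1R)-1-[(1S,2S)-2-(1,3-dioxolan-2-yl)-2,6,6-trimethylcyclohexyl]but-3-yn-1-ol | C#CC[C@@H](O)[C@H]1C(C)(C)CCC[C@]1(C)C1OCCO1 | intermediate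
14 | (1R)-1-[(1S,2S)-2-(1,3-dioxolan-2-yl)-2,6,6-trimethylcyclohexyl]but-3-yn-1-yl acetate | C#CC[C@@H](OC(C)=O)[C@H]1C(C)(C)CCC[C@]1(C)C1OCCO1 | intermediate
15 | (1R)-1-[(1S,2S)-2-formyl-2,6,6-trimethylcyclohexyl]but-3-yn-1-yl acetate | C#CC[C@@H](OC(C)=O)[C@H]1C(C)(C)CCC[C@]1(C)C=O | intermediate
16 | (3S)-5-methoxy-3-methyl-5-oxopentanoic acid | COC(=O)C[C@@H](C)CC(=O)O | starting material
17 | methyl (3S)-5-hydroxy-3-methylpentanoate | COC(=O)C[C@@H](C)CCO | intermediate
18 | methyl (3R)-5-iodo-3-methylpentanoate | COC(=O)C[C@@H](C)CCI | intermediate
19 | [(3R)-5-methoxy-3-methyl-5-oxopentyl]triphenylphosphonium iodide | COC(=O)C[C@@H](C)CC[P+](c1ccccc1)(c1ccccc1)c1ccccc1.[I-] | intermediate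
20 | methyl (3R)-3-methyl-5-(triphenyl-λ5-phosphanylidene)pentanoate | COC(=O)C[C@@H](C)CC=P(c1ccccc1)(c1ccccc1)c1ccccc1 | intermediate (not isolated)
21 | methyl (3S,5Z)-6-[(1R,2S)-2-[(1R)-1-acetoxybut-3-yn-1-yl]-1,3,3-trimethylcyclohexyl]-3-methylhex-5-enoate | COC(=O)C[C@@H](C)C/C=C\[C@@]1(C)CCCC(C)(C)[C@@H]1[C@H](OC(C)=O)CC#C | intermediate
22 | methyl (13R)-6β-acetoxylabda-8(17),11E-dien-15-oate (5S,6R,9S,10R) | COC(=O)C[C@@H](C)/C=C/[C@@H]1[C@@]2(C)CCCC(C)(C)[C@@H]2[C@H](OC(C)=O)CC1=C | intermediate
23 | methyl (13R)-6β-acetoxy-8α-hydroperoxylabd-11E-en-15-oate | COC(=O)C[C@@H](C)/C=C/[C@@H]1[C@@]2(C)CCCC(C)(C)[C@@H]2[C@H](OC(C)=O)C[C@@]1(C)OO | intermediate (not isolated)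
24 | methyl (13R)-6β-acetoxy-8α-hydroxylabd-11E-en-15-oate (5S,6R,8R,9R,10S) | COC(=O)C[C@@H](C)/C=C/[C@@H]1[C@@]2(C)CCCC(C)(C)[C@@H]2[C@H](OC(C)=O)C[C@@]1(C)O | intermediate
25 | methyl (13S)-6β-acetoxy-8α-hydroxylabdan-15-oate (5S,6R,8R,9R,10S) | COC(=O)C[C@@H](C)CC[C@@H]1[C@@]2(C)CCCC(C)(C)[C@@H]2[C@H](OC(C)=O)C[C@@]1(C)O | target

## Step count and least certain steps

Total: 16 steps. Longest linear sequence: 13 steps (steps 1–9 and 13–16). The chain fragment takes 3 steps (10–12).

Step 14 (key step). Insertion into the hindered Z alkene beside quaternary C10 may be slow, which would let the alkyne oligomerise or add acetic acid. β-Hydride elimination may go toward C9–H and give the conjugated diene. The palladium hydride may move the 11-ene toward C13 and erode that centre, and face selectivity at C9 may be incomplete. Fallback, a radical closure in place of the organopalladium one: it sets out from 21. Bu3SnH and AIBN in PhH at 80 °C add a stannyl radical to C17; the C8 vinyl radical closes 6-exo onto C9 through the same chair, and the C11 radical is reduced, giving methyl (13S)-6β-acetoxy-17-(tributylstannyl)labd-8(17)-en-15-oate F1. Protodestannylation with HCl in CH2Cl2 gives methyl (13S)-6β-acetoxylabd-8(17)-en-15-oate F2. The hydration conditions of step 15 applied to F2 lead directly to 25, where the fallback rejoins the route with no hydrogenation needed.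

Step 7. Addition to a formyl group flanked by two quaternary carbons may be sluggish, and face selection by the borane may be incomplete or opposed by the substrate. Fallback, oxidation followed by catalyst-controlled reduction: it sets out from 11. Propargyl bromide and Zn in THF give the C6-epimeric alcohols (1RS)-1-[(1S,2S)-2-(1,3-dioxolan-2-yl)-2,6,6-trimethylcyclohexyl]but-3-yn-1-ol F3. Dess–Martin periodinane buffered with NaHCO3 gives the ketone 1-[(1S,2S)-2-(1,3-dioxolan-2-yl)-2,6,6-trimethylcyclohexyl]but-3-yn-1-one F4, used at once to avoid isomerisation to the allenyl ketone. Corey–Bakshi–Shibata reduction with the (S)-methyl oxazaborolidine and BH3·SMe2 (large group = ring carbon, small group = propargyl) should return 13, where the fallback rejoins the route.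

Step 1. The uncatalysed cycloaddition of this doubly activated dienophile may compete and erode enantioselectivity, and ester-directed regiochemistry may intrude. Fallback, Lewis-acid catalysis with a less basic diene: it sets out from 1. The carbamate diene methyl benzyl{(1E)-3-[(tert-butyldimethylsilyl)oxy]buta-1,3-dien-1-yl}carbamate F5 replaces 2. The catalyst is [Cr(salen)]SbF6, a cationic complex of trivalent chromium in which salen is the dianion of (1R,2R)-N,N'-bis(3,5-di-tert-butylsalicylidene)cyclohexane-1,2-diamine, used in CH2Cl2 at −40 °C. This should give ethyl (1S,5S,6R)-5-[benzyl(methoxycarbonyl)amino]-6-formyl-6-methyl-3-[(tert-butyldimethylsilyl)oxy]cyclohex-3-ene-1-carboxylate F6. Aqueous HF in MeCN then eliminates the carbamate and returns 4, where the fallback rejoins the route.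

Step 15. Oxygen capture at C8 may not be fully α-selective, hydrogen-atom transfer may also reach the 11-ene, and reversible transfer may isomerise the exocyclic alkene into the ring.

Step 6. The hindered ester may be reduced slowly and then over-reduced on warming, giving mixtures of ester, aldehyde and alcohol. Fallback, full reduction and re-oxidation: it sets out from 10. LiAlH4 in THF at 0 °C gives [(1S,2S)-2-(1,3-dioxolan-2-yl)-2,6,6-trimethylcyclohexyl]methanol F7, and Dess–Martin periodinane returns 11, where the fallback rejoins the route.

## Further compounds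

F1 | step 14 | methyl (13S)-6β-acetoxy-17-(tributylstannyl)labd-8(17)-en-15-oate (E/Z mixture at C8=C17) | COC(=O)C[C@@H](C)CC[C@@H]1[C@@]2(C)CCCC(C)(C)[C@@H]2[C@H](OC(C)=O)CC1=C[Sn](CCCC)(CCCC)CCCC
F2 | step 14 | methyl (13S)-6β-acetoxylabd-8(17)-en-15-oate | COC(=O)C[C@@H](C)CC[C@@H]1[C@@]2(C)CCCC(C)(C)[C@@H]2[C@H](OC(C)=O)CC1=C
F3 | step 7 | (1RS)-1-[(1S,2S)-2-(1,3-dioxolan-2-yl)-2,6,6-trimethylcyclohexyl]but-3-yn-1-ol (C6 epimers) | C#CCC(O)[C@H]1C(C)(C)CCC[C@]1(C)C1OCCO1
F4 | step 7 | 1-[(1S,2S)-2-(1,3-dioxolan-2-yl)-2,6,6-trimethylcyclohexyl]but-3-yn-1-one | C#CCC(=O)[C@H]1C(C)(C)CCC[C@]1(C)C1OCCO1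
F5 | step 1 | methyl benzyl{(1E)-3-[(tert-butyldimethylsilyl)oxy]buta-1,3-dien-1-yl}carbamate | COC(=O)N(Cc1ccccc1)/C=C/C(=C)O[Si](C)(C)C(C)(C)C
F6 | step 1 | ethyl (1S,5S,6R)-5-[benzyl(methoxycarbonyl)amino]-6-formyl-6-methyl-3-[(tert-butyldimethylsilyl)oxy]cyclohex-3-ene-1-carboxylate | CCOC(=O)[C@H]1CC(O[Si](C)(C)C(C)(C)C)=C[C@H](N(Cc2ccccc2)C(=O)OC)[C@]1(C)C=O
F7 | step 6 | [(1S,2S)-2-(1,3-dioxolan-2-yl)-2,6,6-trimethylcyclohexyl]methanol | OC[C@H]1C(C)(C)CCC[C@]1(C)C1OCCO1
A1 | alternative 1 | trans-fused 6-(tert-butyldimethylsilyloxy)-8β-methyl bicyclic C11 aldehyde (labdane numbering; 5α-H, 9β-formyl, 10β-methyl, C6=C7 silyl enol ether) | O=C[C@@H]1[C@@]2(C)CCCC(C)(C)[C@@H]2C(O[Si](C)(C)C(C)(C)C)=C[C@@H]1C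
A2 | alternative 1 | (2E,8Z,10E)-9-[(tert-butyldimethylsilyl)oxy]-3,7,7-trimethyldodeca-2,8,10-trienal | O=C/C=C(\C)CCCC(C)(C)/C=C(O[Si](C)(C)C(C)(C)C)/C=C/C
A3 | alternative 2 | 3α-hydroxy-4,4,10-trimethyl-trans-decalin-6,8-dione (labdane numbering) | O=C1C[C@@]2(C)CC[C@@H](O)C(C)(C)[C@@H]2C(=O)C1
A4 | alternative 2 | 3-{2-[(2R)-3,3-dimethyloxiran-2-yl]ethyl}-1,5-dimethoxy-3-methylcyclohexa-1,4-diene | COC1=CC(C)(CC[C@H]2OC2(C)C)C=C(OC)C1
A5 | alternative 3 | methyl 8α-(tert-butylperoxy)-6-oxolabdan-15-oate | COC(=O)C[C@@H](C)CC[C@@H]1[C@@]2(C)CCCC(C)(C)[C@@H]2C(=O)C[C@@]1(C)OOC(C)(C)C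
A6 | alternative 3 | methyl (3S)-6-(2-formyl-1,3,3-trimethylcyclohexyl)-3,7-dimethyloct-7-enoate (labdane numbering; 5α-H, 9α-H, 10β-methyl) | COC(=O)C[C@@H](C)CC[C@@H](C(C)=C)[C@@]1(C)CCCC(C)(C)[C@@H]1C=O
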